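**Retrosynthetic overview**

1. Endgame in reverse: 16 ⇐ debenzylation of 15 ⇐ O-acetylation of hydroxyquinone 14 ⇐ epoxide-to-enol isomerisation of 13 ⇐ monoepoxidation of the symmetric quinone 12 ⇐ oxidative demethylation of 4-methoxyphenol 11.
2. The strategy rests on the central six-membered ring with para oxygens: C1 (C=O), C2 (C–OAc), C3 (C–aryl), C4 (C=O), C5 (C–H), C6 (C–aryl).
3. Key disconnection of C1–C2, C3–C4 and C4–C5: C1/C6/C5 come from the methoxy(1-arylvinyl)carbene ligand of 8, C2/C3 from terminal alkyne 9, and C4 from one CO ligand on chromium (Dötz benzannulation).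
4. Ring order: both 4-oxygenated benzene rings are bought; the central ring is the only ring formed (step 3). Complex 8 comes from acetophenone 1 by Shapiro reaction, addition to Cr(CO)6 and O-methylation.

Key step: step 3

Remark on the chemistry: the target has no stereocentre. Epoxide 13 forms as a racemate and both of its stereocentres are erased in step 6. Compounds 1, 2, 4 and 9 are taken as bought.

**Route**

Step 1
Reactants: 1 4'-benzyloxyacetophenone; 2 2,4,6-triisopropylbenzenesulfonyl hydrazide
Product: 3 (E)-N'-{1-[4-(benzyloxy)phenyl]ethylidene}-2,4,6-triisopropylbenzenesulfonohydrazide (trisylhydrazone of 1)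
Conditions: 2 (1.05 equiv), conc. HCl (cat.), MeOH, rt
Reagents that add atoms: none
Why: Acid-catalysed hydrazone condensation of a methyl ketone should proceed cleanly, and the trisyl group is chosen because its ortho isopropyl groups block ortho-lithiation and ease the later fragmentation.

Step 2
Reactants: 3 trisylhydrazone of 1; 4 chromium hexacarbonyl Cr(CO)6
Product: 8 pentacarbonyl{methoxy[1-(4-(benzyloxy)phenyl)vinyl]carbene}chromium, via dilithiated hydrazone 5 (not isolated), via vinyllithium 6 (not isolated), via lithium acylchromate 7 (not isolated)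
Conditions: n-BuLi (2.1 equiv), THF, −78 → 0 °C; then Cr(CO)6, THF, 0 °C → rt; evaporate; Me3OBF4 (1.5 equiv), CH2Cl2, 0 °C
Reagents that add atoms: trimethyloxonium tetrafluoroborate, C[O+](C)C.F[B-](F)(F)F
Why: A Shapiro reaction (double deprotonation, then loss of sulfinate and N2) should give the 1-arylvinyllithium, which adds to a CO ligand of zerovalent Cr(CO)6, and the acylchromate is O-methylated by Me3OBF4 in the classical Fischer carbene synthesis.

Step 3
Reactants: 8 pentacarbonyl{methoxy[1-(4-(benzyloxy)phenyl)vinyl]carbene}chromium; 9 1-(benzyloxy)-4-ethynylbenzene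
Product: 11 2,5-bis[4-(benzyloxy)phenyl]-4-methoxyphenol, via chromium tricarbonyl arene complex 10 (not isolated)
Conditions: 9 (1.5 equiv), THF (0.05 M), 50 °C, Ar; then air, Et2O, rt
Reagents that add atoms: none
Why: Thermal loss of one cis CO from 8 lets alkyne 9 bind and insert into the Cr=C bond (C1–C2), the vinylcarbene so formed takes up a CO ligand (C3–C4) to give a chromium-bound dienylketene, and this closes between the ketene carbon C4 and the vinyl CH2 carbon C5 and tautomerises to the phenol, held first as its Cr(CO)3 complex 10 and freed by air. The closest known reaction type is the Dötz benzannulation of alkenyl Fischer carbene complexes with terminal alkynes, of which this is a direct case. The one new ring, the central carbocycle, is closed by 6π electrocyclisation of the metal-templated dienylketene, and no stereocentre is formed. The step needs the aryl-bearing alkyne carbon to bond to the CO carbon, and the steric preference of terminal alkynes secures this, since the unsubstituted terminus bonds to the carbene carbon and the aryl group ends ortho to the new OH. It also needs CO insertion to outrun CO-free cyclopentannulation, which an alkenyl carbene substituent, the methoxy donor and THF at moderate temperature favour. The carbene oxygen and the inserted CO oxygen end para to each other, which is the relation step 4 turns into the quinone.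

Step 4
Reactants: 11 2,5-bis[4-(benzyloxy)phenyl]-4-methoxyphenol
Product: 12 2,5-bis[4-(benzyloxy)phenyl]-1,4-benzoquinone
Conditions: (NH4)2Ce(NO3)6 (2.2 equiv), MeCN/THF/H2O, 0 °C
Reagents that add atoms: water, O
Why: Oxidative demethylation of a 4-methoxyphenol by tetravalent cerium should run through the oxocarbenium ion and its hemiketal, water supplying the new carbonyl oxygen, while the benzyl aryl ethers are much harder to oxidise.

Step 5
Reactants: 12 2,5-bis[4-(benzyloxy)phenyl]-1,4-benzoquinone
Product: 13 rac-(1S,6R)-1,4-bis[4-(benzyloxy)phenyl]-7-oxabicyclo[4.1.0]hept-3-ene-2,5-dione (cis-fused monoepoxide of 12)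
Conditions: 30% aq. H2O2 (1.1 equiv), Na2CO3 (0.5 equiv), THF/H2O, 0 °C
Reagents that add atoms: hydrogen peroxide, OO
Why: In this Weitz–Scheffer nucleophilic epoxidation hydroperoxide should add to the unsubstituted ring carbon and the enolate close onto the O–O bond; the two ring alkenes are symmetry-equivalent, so only one monoepoxide can form, and its two stereocentres arise as the racemic cis pair enforced by the three-membered ring fusion.

Step 6
Reactants: 13 monoepoxide of 12
Product: 14 2,5-bis[4-(benzyloxy)phenyl]-3-hydroxy-1,4-benzoquinone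
Conditions: TsOH·H2O (0.2 equiv), CH2Cl2, rt
Reagents that add atoms: none
Why: Acid-catalysed epoxide-to-enol isomerisation should open the C–O bond at the aryl-bearing carbon (cation stabilised by the 4-benzyloxyphenyl group) and lose the proton of the neighbouring CH, giving the hydroxyquinone as in the known conversion of quinone epoxides into hydroxyquinones.

Step 7
Reactants: 14 2,5-bis[4-(benzyloxy)phenyl]-3-hydroxy-1,4-benzoquinone
Product: 15 3-acetoxy-2,5-bis[4-(benzyloxy)phenyl]-1,4-benzoquinone
Conditions: Ac2O (1.5 equiv), pyridine (2 equiv), CH2Cl2, 0 °C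
Reagents that add atoms: acetic anhydride, CC(=O)OC(C)=O
Why: O-Acylation of the only free hydroxyl, an acidic vinylogous carboxylic acid OH, with Ac2O and pyridine should give the enol acetate.

Step 8
Reactants: 15 3-acetoxy-2,5-bis[4-(benzyloxy)phenyl]-1,4-benzoquinone
Product: 16 Neonambiquinone A, 3-acetoxy-2,5-bis(4-hydroxyphenyl)-1,4-benzoquinone
Conditions: BCl3 (1 M in CH2Cl2, 5 equiv), pentamethylbenzene (6 equiv), CH2Cl2, −78 °C; cold pH 7 phosphate buffer
Reagents that add atoms: none
Why: Lewis-acid cleavage of aryl benzyl ethers by BCl3, with pentamethylbenzene trapping the benzyl cation by Friedel–Crafts alkylation, should proceed at −78 °C, where esters and the quinone are expected to survive.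

**Compound list**

1 | 4'-benzyloxyacetophenone | CC(=O)c1ccc(OCc2ccccc2)cc1 | starting material
2 | 2,4,6-triisopropylbenzenesulfonyl hydrazide | NNS(=O)(=O)c1c(C(C)C)cc(C(C)C)cc1C(C)C | starting material
3 | (E)-N'-{1-[4-(benzyloxy)phenyl]ethylidene}-2,4,6-triisopropylbenzenesulfonohydrazide | C/C(=N\NS(=O)(=O)c1c(C(C)C)cc(C(C)C)cc1C(C)C)c1ccc(OCc2ccccc2)cc1 | intermediate
4 | chromium hexacarbonyl Cr(CO)6 | O=C=[Cr](=C=O)(=C=O)(=C=O)(=C=O)=C=O | starting material
5 | dilithiated hydrazone (lithium on the methyl carbon and on the sulfonamide nitrogen of 3) | [Li]C/C(=N\N([Li])S(=O)(=O)c1c(C(C)C)cc(C(C)C)cc1C(C)C)c1ccc(OCc2ccccc2)cc1 | intermediate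
6 | {1-[4-(benzyloxy)phenyl]vinyl}lithium | [Li]C(=C)c1ccc(OCc2ccccc2)cc1 | intermediate
7 | lithium pentacarbonyl{1-oxido-2-[4-(benzyloxy)phenyl]prop-2-en-1-ylidene}chromate (lithium acylchromate) | [Li+].[O-]C(C(=C)c1ccc(OCc2ccccc2)cc1)=[Cr](=C=O)(=C=O)(=C=O)(=C=O)=C=O | intermediate
8 | pentacarbonyl{methoxy[1-(4-(benzyloxy)phenyl)vinyl]carbene}chromium | COC(C(=C)c1ccc(OCc2ccccc2)cc1)=[Cr](=C=O)(=C=O)(=C=O)(=C=O)=C=O | intermediate
9 | 1-(benzyloxy)-4-ethynylbenzene | C#Cc1ccc(OCc2ccccc2)cc1 | starting material
10 | tricarbonyl{η6-2,5-bis[4-(benzyloxy)phenyl]-4-methoxyphenol}chromium, Cr(CO)3 on the new central ring (SMILES written as arene and Cr(CO)3 fragment joined by a dot) | COc1cc(c2ccc(OCc3ccccc3)cc2)c(O)cc1c1ccc(OCc2ccccc2)cc1.O=C=[Cr](=C=O)=C=O | intermediate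
11 | 2,5-bis[4-(benzyloxy)phenyl]-4-methoxyphenol | COc1cc(c2ccc(OCc3ccccc3)cc2)c(O)cc1c1ccc(OCc2ccccc2)cc1 | intermediate
12 | 2,5-bis[4-(benzyloxy)phenyl]-1,4-benzoquinone | O=C1C=C(c2ccc(OCc3ccccc3)cc2)C(=O)C=C1c1ccc(OCc2ccccc2)cc1 | intermediate
13 | rac-(1S,6R)-1,4-bis[4-(benzyloxy)phenyl]-7-oxabicyclo[4.1.0]hept-3-ene-2,5-dione (racemic; one enantiomer drawn) | O=C1C=C(c2ccc(OCc3ccccc3)cc2)C(=O)[C@@H]2O[C@]12c1ccc(OCc2ccccc2)cc1 | intermediate
14 | 2,5-bis[4-(benzyloxy)phenyl]-3-hydroxy-1,4-benzoquinone | OC1=C(c2ccc(OCc3ccccc3)cc2)C(=O)C=C(c2ccc(OCc3ccccc3)cc2)C1=O | intermediate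
15 | 3-acetoxy-2,5-bis[4-(benzyloxy)phenyl]-1,4-benzoquinone | CC(=O)OC1=C(c2ccc(OCc3ccccc3)cc2)C(=O)C=C(c2ccc(OCc3ccccc3)cc2)C1=O | intermediate
16 | Neonambiquinone A, 3-acetoxy-2,5-bis(4-hydroxyphenyl)-1,4-benzoquinone | CC(=O)OC1=C(c2ccc(O)cc2)C(=O)C=C(c2ccc(O)cc2)C1=O | target

**Step count**

Total steps: 8. Longest linear sequence: 8 steps (from 1 to 16).

**Steps most likely to fail**

1. Step 3 (key step). The alkyne may insert with the wrong orientation, CO insertion may be skipped in favour of cyclopentannulation, the arylacetylene may oligomerise on chromium, or the α-arylvinyl carbene complex may decompose before it reacts.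
Fallback: the same type of dienylketene is generated thermally, without metal, by a Moore rearrangement. The fallback sets out from trisylhydrazone 3 and comes back to the route at hydroxyquinone 14, bypassing steps 3 to 6. Bought 1-(benzyloxy)-4-bromobenzene is lithiated with n-BuLi in THF at −78 °C to 4-benzyloxyphenyllithium F1. F1 adds once to bought dimethyl squarate to give 4-[4-(benzyloxy)phenyl]-4-hydroxy-2,3-dimethoxycyclobut-2-en-1-one F2. Catalytic conc. HCl in CH2Cl2 collapses F2, with loss of methanol, to 3-[4-(benzyloxy)phenyl]-4-methoxycyclobut-3-ene-1,2-dione F3. Vinyllithium 6, made from 3 as in step 2, should add at −78 °C to the ketone carbonyl next to the methoxy-bearing carbon, giving 2-[4-(benzyloxy)phenyl]-4-{1-[4-(benzyloxy)phenyl]vinyl}-4-hydroxy-3-methoxycyclobut-2-en-1-one F4. Heating F4 in toluene at reflux should open the four-membered ring to the dienylketene, which closes by 6π electrocyclisation and tautomerises to 2,5-bis[4-(benzyloxy)phenyl]-3-methoxybenzene-1,4-diol F5. Ag2O oxidises F5 to 2,5-bis[4-(benzyloxy)phenyl]-3-methoxy-1,4-benzoquinone F6. Aqueous NaOH in THF/MeOH followed by acidification hydrolyses this vinylogous ester to 14.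

2. Step 5. Alkaline peroxide may over-oxidise: a second epoxidation of the remaining ene-dione, hydroxide attack with ring cleavage, or premature isomerisation followed by oxidative degradation of the hydroxyquinone.
Fallback: the oxygen is introduced by oxidative amination and hydrolysis. The fallback sets out from quinone 12 and comes back at hydroxyquinone 14, bypassing step 6 as well. Morpholine (3 equiv) with Cu(OAc)2 (cat.) under air in EtOH/CH2Cl2 should add to one of the two equivalent C–H positions to give 2,5-bis[4-(benzyloxy)phenyl]-3-morpholinobenzene-1,4-diol F7. F7 is oxidised in the same flask to 2,5-bis[4-(benzyloxy)phenyl]-3-morpholino-1,4-benzoquinone F8. Dilute aqueous HCl in dioxane at 60 °C hydrolyses this vinylogous amide to 14.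

3. Step 8. The labile enol acetate may be lost through Lewis-acid-assisted acyl cleavage or during the quench, or debenzylation may stop at the monobenzyl stage.
Fallback: the benzyl groups are removed reductively and the quinone is restored afterwards. The fallback sets out from acetate 15 and comes back at target 16. H2 (1 atm) over palladium on carbon (Pd/C) in EtOAc at rt should reduce the quinone and cleave both benzyl ethers to 3,6-dihydroxy-2,5-bis(4-hydroxyphenyl)phenyl acetate F9. F9 is filtered under argon and oxidised at once with Ag2O and MgSO4 in EtOAc to 16. The hydroquinone stage is kept short and neutral to limit acetyl migration to the neighbouring hydroxyl.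

**Further compounds**

F1 | step 3 | 4-benzyloxyphenyllithium | [Li]c1ccc(OCc2ccccc2)cc1
F2 | step 3 | 4-[4-(benzyloxy)phenyl]-4-hydroxy-2,3-dimethoxycyclobut-2-en-1-one (racemic) | COC1=C(OC)C(O)(c2ccc(OCc3ccccc3)cc2)C1=O
F3 | step 3 | 3-[4-(benzyloxy)phenyl]-4-methoxycyclobut-3-ene-1,2-dione | COC1=C(c2ccc(OCc3ccccc3)cc2)C(=O)C1=O
F4 | step 3 | 2-[4-(benzyloxy)phenyl]-4-{1-[4-(benzyloxy)phenyl]vinyl}-4-hydroxy-3-methoxycyclobut-2-en-1-one (racemic) | COC1=C(c2ccc(OCc3ccccc3)cc2)C(=O)C1(O)C(=C)c1ccc(OCc2ccccc2)cc1
F5 | step 3 | 2,5-bis[4-(benzyloxy)phenyl]-3-methoxybenzene-1,4-diol | COc1c(c2ccc(OCc3ccccc3)cc2)c(O)cc(c2ccc(OCc3ccccc3)cc2)c1O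
F6 | step 3 | 2,5-bis[4-(benzyloxy)phenyl]-3-methoxy-1,4-benzoquinone | COC1=C(c2ccc(OCc3ccccc3)cc2)C(=O)C=C(c2ccc(OCc3ccccc3)cc2)C1=O
F7 | step 5 | 2,5-bis[4-(benzyloxy)phenyl]-3-morpholinobenzene-1,4-diol | Oc1cc(c2ccc(OCc3ccccc3)cc2)c(O)c(N2CCOCC2)c1c1ccc(OCc2ccccc2)cc1
F8 | step 5 | 2,5-bis[4-(benzyloxy)phenyl]-3-morpholino-1,4-benzoquinone | O=C1C=C(c2ccc(OCc3ccccc3)cc2)C(=O)C(N2CCOCC2)=C1c1ccc(OCc2ccccc2)cc1
F9 | step 8 | 3,6-dihydroxy-2,5-bis(4-hydroxyphenyl)phenyl acetate | CC(=O)Oc1c(c2ccc(O)cc2)c(O)cc(c2ccc(O)cc2)c1O
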